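**Retrosynthetic overview**
1. Gnetumontanin B ⇐ nona-O-methyl ether (BBr3) ⇐ open-chain C2 alcohol with a MOM-masked ring-A phenol (acid closes O1–C2, trans) ⇐ C2 boronic ester (C–B oxidation).
2. Feature used: the C2–C3 ethane unit of the dihydrobenzofuran fused to ring A (the styryl-bearing ring). C3 carries C3a of ring A and the 3,5-dioxygenated phenyl ring; C2 carries O1 and C7' of ring B. This is an (E)-alkenylboron unit to which two aryl groups have been added, with boron standing in for O1.
3. Key disconnection: C2–C7' and C3–aryl in one palladium-catalysed conjunctive coupling of the ring-A (E)-alkenyl B(mac) ester, the C7' aryllithium of the ring-B dihydrobenzofuran and 3,5-dimethoxyphenyl triflate. The hindered mac diol ester is used instead of a pinacol ester because β-substituted alkenyl ate complexes of pinacol tend to transmetalate directly.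
4. Fragments: ring-A boronate from 4-bromo-2-hydroxy-6-methoxybenzaldehyde (MOM, Heck, alkyne, hydroboration). Ring-B bromide from 2-bromo-5-methoxyphenol by a donor/donor rhodium-carbene C–H insertion that sets C3', then acid equilibration of C2' to trans.
5. Ring order: dihydrobenzofuran on ring B (C2'–C3' bond) first, dihydrobenzofuran on ring A (O1–C2 bond) last.

Key step: step 14

Assumption: The Rh2(PTAD)4 enantiomer is to be the one that delivers the C3' (S) center. (Sp,Sp)-MandyPhos is taken as the catalyst enantiomer whose facial preference gives the C3 (S) center drawn; should it induce the opposite sense on these substrates, its mirror-image form is used with no other change.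

**Route**

Step 1
Reactants: 1 4-bromo-2-hydroxy-6-methoxybenzaldehyde
Product: 2 4-bromo-2-methoxy-6-(methoxymethoxy)benzaldehyde
Conditions: MOMCl, i-Pr2NEt, CH2Cl2, 0 °C→rt
Reagents that add atoms: chloromethyl methyl ether, COCCl
Why: O-alkylation of the chelated phenol (MOM ether formation) masks the oxygen that becomes O1 as an acetal that should survive the base, organolithium and palladium steps and is removed by acid in step 16.

Step 2
Reactants: 2 4-bromo-2-methoxy-6-(methoxymethoxy)benzaldehyde; 3 4-methoxystyrene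
Product: 4 2-methoxy-6-(methoxymethoxy)-4-[(E)-2-(4-methoxyphenyl)ethenyl]benzaldehyde
Conditions: Pd(OAc)2 (3 mol %), P(o-tol)3 (6 mol %), Et3N, DMF, 100 °C
Reagents that add atoms: none
Why: Mizoroki–Heck reaction of an aryl bromide activated by the para formyl group with a terminal styrene, in which syn insertion and syn β-hydride elimination should give the (E)-stilbene.

Step 3
Reactants: 4 2-methoxy-6-(methoxymethoxy)-4-[(E)-2-(4-methoxyphenyl)ethenyl]benzaldehyde
Product: 5 2-ethynyl-1-methoxy-3-(methoxymethoxy)-5-[(E)-2-(4-methoxyphenyl)ethenyl]benzene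
Conditions: dimethyl (1-diazo-2-oxopropyl)phosphonate, K2CO3, MeOH, rt
Reagents that add atoms: dimethyl (1-diazo-2-oxopropyl)phosphonate, CC(=O)C(=[N+]=[N-])P(=O)(OC)OC
Why: Ohira–Bestmann (Seyferth–Gilbert) homologation of a non-enolisable aryl aldehyde under mild carbonate conditions that should leave the MOM acetal and the stilbene untouched.

Step 4
Reactants: 6 acenaphthoquinone
Product: 7 mac diol, cis-1,2-dimethyl-1,2-dihydroacenaphthylene-1,2-diol (meso, 1R,2S)
Conditions: AlMe3 (3 equiv), toluene, 0 °C→rt; then 1 M HCl, 0 °C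
Reagents that add atoms: trimethylaluminium, C[Al](C)C
Why: Double 1,2-addition of methyl to the 1,2-diketone, in which the second methyl should enter anti to the first aluminium alkoxide so that the two hydroxyl groups end up cis, the only arrangement that can form the five-membered boronate.

Step 5
Reactants: 5 2-ethynyl-1-methoxy-3-(methoxymethoxy)-5-[(E)-2-(4-methoxyphenyl)ethenyl]benzene; 7 mac diol
Product: 9 ring-A (E)-alkenyl B(mac) ester, via alkenyl catecholboronate 8 (not isolated)
Conditions: catecholborane, Cy2BH (10 mol %), THF, rt; then 7, rt; aqueous NaHCO3 wash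
Reagents that add atoms: catecholborane, B1Oc2ccccc2O1
Why: Hydroboration of the terminal alkyne (syn addition, boron to the terminal carbon) gives the (E)-alkenylboronate, and the labile catechol ester is exchanged by transesterification for the hindered mac diol, the boron ligand that keeps β-substituted alkenyl ate complexes on the 1,2-shift path.

Step 6
Reactants: 10 3,5-dimethoxyphenol
Product: 11 3,5-dimethoxyphenyl trifluoromethanesulfonate
Conditions: Tf2O, pyridine, CH2Cl2, 0 °C
Reagents that add atoms: trifluoromethanesulfonic anhydride, O=S(=O)(OS(=O)(=O)C(F)(F)F)C(F)(F)F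
Why: O-sulfonylation of the phenol gives the aryl triflate, whose weakly coordinating leaving group provides the cationic arylpalladium needed in step 14.

Step 7
Reactants: 12 2-bromo-5-methoxyphenol
Product: 13 3-bromo-2-hydroxy-6-methoxybenzaldehyde
Conditions: MgCl2, Et3N, (CH2O)n, MeCN, reflux; then 1 M HCl
Reagents that add atoms: paraformaldehyde (as formaldehyde), C=O
Why: Magnesium-mediated ortho-formylation (Casnati–Skattebøl) takes place only ortho to the phenoxide, and with one ortho position blocked by bromine the only site left is the carbon between the two oxygens, which places bromine next to the future O1'.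

Step 8
Reactants: 13 3-bromo-2-hydroxy-6-methoxybenzaldehyde; 14 2,4-dimethoxybenzyl alcohol
Product: 15 3-bromo-2-[(2,4-dimethoxybenzyl)oxy]-6-methoxybenzaldehyde
Conditions: PPh3, DIAD, THF, 0 °C→rt
Reagents that add atoms: none
Why: Mitsunobu etherification of the acidic salicylaldehyde hydroxyl with a primary benzylic alcohol installs the O–CH2–aryl unit whose carbon becomes C2', without use of the unstable 2,4-dimethoxybenzyl halide.

Step 9
Reactants: 15 3-bromo-2-[(2,4-dimethoxybenzyl)oxy]-6-methoxybenzaldehyde; 16 3,5-dimethoxyphenylmagnesium bromide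
Product: 17 {3-bromo-2-[(2,4-dimethoxybenzyl)oxy]-6-methoxyphenyl}(3,5-dimethoxyphenyl)methanol (racemic)
Conditions: 16 (THF solution), THF, −20→0 °C; then H2O
Reagents that add atoms: none
Why: Grignard 1,2-addition to the aldehyde, with the aryl bromide and the benzylic ether inert to ArMgBr at low temperature; the racemic carbinol center is removed in step 10.

Step 10
Reactants: 17 the diaryl carbinol
Product: 18 {3-bromo-2-[(2,4-dimethoxybenzyl)oxy]-6-methoxyphenyl}(3,5-dimethoxyphenyl)methanone
Conditions: Dess–Martin periodinane, CH2Cl2, rt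
Reagents that add atoms: none
Why: Dess–Martin oxidation of a secondary diaryl carbinol under near-neutral conditions should give the ketone without cleaving the acid-labile dimethoxybenzyl ether.

Step 11
Reactants: 18 the diaryl ketone
Product: 19 hydrazone of 18
Conditions: N2H4·H2O (excess), AcOH (cat.), n-BuOH, 110 °C, sealed tube
Reagents that add atoms: hydrazine hydrate, NN.O
Why: Condensation of hydrazine with the diaryl ketone (hydrazone formation), driven by excess reagent and heat because the carbonyl carries a 2,6-disubstituted ring.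

Step 12
Reactants: 19 hydrazone of 18
Product: 21 (2R,3S)-7-bromo-2-(2,4-dimethoxyphenyl)-3-(3,5-dimethoxyphenyl)-4-methoxy-2,3-dihydrobenzofuran (cis), via diaryldiazomethane 20 (not isolated)
Conditions: MnO2, CH2Cl2, 0 °C, filter; then Rh2(PTAD)4 (1 mol %, its enantiomer chosen for 2R,3S), CH2Cl2, 0 °C→rt, slow addition
Reagents that add atoms: none
Why: Oxidation of the hydrazone gives the diaryldiazomethane, and the chiral dirhodium tetracarboxylate turns it into a donor/donor carbene that inserts into the doubly activated benzylic ether C–H bond through a five-membered transition state (enantioselective intramolecular C–H insertion), the catalyst setting C3' (S) and the cis C2' center, while the methoxy C–H bonds on the other ortho oxygen are far less reactive.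

Step 13
Reactants: 21 the cis dihydrobenzofuran
Product: 22 (2S,3S)-7-bromo-2-(2,4-dimethoxyphenyl)-3-(3,5-dimethoxyphenyl)-4-methoxy-2,3-dihydrobenzofuran (trans, fragment 2)
Conditions: TFA (5 equiv), CH2Cl2, 0 °C→rt
Reagents that add atoms: none
Why: Acid opens the C2'–O1' bond to the 2,4-dimethoxybenzylic cation and reclosure under thermodynamic control (epimerization by reversible ionization) should give the trans isomer, so C2' becomes S relative to the untouched C3' (S) center.

Step 14
Reactants: 22 fragment 2 bromide; 9 ring-A (E)-alkenyl B(mac) ester; 11 3,5-dimethoxyphenyl trifluoromethanesulfonate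
Product: 25 B(mac) ester of the (1R,2S)-1,2,2-triarylethylboronic acid, via ring-B aryllithium 23 (not isolated), via lithium boron ate complex 24 (not isolated)
Conditions: 22, t-BuLi (2.0 equiv), THF, −78 °C; 9, −78 °C→rt; then 11, Pd(OAc)2 (5 mol %), (Sp,Sp)-MandyPhos (6 mol %), KOTf (2 equiv), THF, 60 °C
Reagents that add atoms: none
Why: Aryllithium 23 adds to the boron of 9 to give ate complex 24; the cationic arylpalladium triflate formed by oxidative addition of 11 to the zerovalent palladium–MandyPhos complex binds the boron-bearing alkene and triggers a 1,2-shift of the ring-B aryl group from boron to C2 while palladium bonds to C3 on the opposite face, and C–C reductive elimination at the benzylic palladium then makes the C3–aryl bond with retention. The closest known reaction type is the enantioselective conjunctive cross-coupling of β-substituted (E)-alkenyl B(mac) ate complexes with aryl triflates, and the β-aryl group with two ortho oxygens is the added demand here. No ring is closed. Anti addition across the (E)-alkene fixes the C2/C3 relationship as (1R,2S) in the ethyl numbering, and the alkene face chosen by the chiral ferrocenyl bisphosphine sets C3 (S), which the distant C2' and C3' centers are not expected to override. The step needs the 1,2-shift in preference to direct boron-to-palladium transfer, which the hindered mac diol and removal of bromide by KOTf should secure, and it needs reaction at the ate alkene only, which follows because the neutral stilbene lacks the anionic boron that drives the shift. The C2 configuration is not critical, since ring closure in step 16 gives the trans ring from this isomer by either an invertive or a cationic path.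

Step 15
Reactants: 25 the triarylethyl B(mac) ester
Product: 26 (1R,2S)-1-[fragment 2 aryl]-2-(3,5-dimethoxyphenyl)-2-{2-methoxy-6-(methoxymethoxy)-4-[(E)-2-(4-methoxyphenyl)ethenyl]phenyl}ethanol
Conditions: NaOH (3 M aq), H2O2 (30 %), THF, 0 °C→rt
Reagents that add atoms: hydrogen peroxide, OO
Why: Oxidation of the C–B bond by hydroperoxide with 1,2-migration from boron to oxygen and retention gives the (1R) benzylic alcohol and returns the mac diol, while the electron-rich stilbene and the MOM acetal are inert to alkaline peroxide.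

Step 16
Reactants: 26 the (1R,2S) alcohol
Product: 28 nona-O-methyl gnetumontanin B (2S,3S,2'S,3'S), via phenol alcohol 27 (not isolated)
Conditions: HCl (1.25 M in MeOH), THF, 0→40 °C
Reagents that add atoms: none
Why: Acid methanolysis removes the MOM acetal and activates the 2,4-dioxygenated benzylic alcohol, and 5-exo capture by the freed phenol gives the trans-2,3-diaryl dihydrobenzofuran (acid-mediated cycloetherification), the isomer expected both from invertive displacement of the (1R) alcohol and from equilibration through the C2 cation, so C2 (S) follows from C3 (S).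

Step 17
Reactants: 28 nona-O-methyl gnetumontanin B
Product: 29 gnetumontanin B
Conditions: BBr3 (1 M in CH2Cl2, 30 equiv), CH2Cl2, −78 °C→rt; then H2O, 0 °C
Reagents that add atoms: none
Why: Lewis acid cleavage of aryl methyl ethers (BBr3 demethylation) should free all nine phenols, since any reversible opening of the two benzylic C–O bonds recloses to the favoured trans rings and the stilbene sits para to C3a, away from any ring that could alkylate it.

**Compound list**
1 | 4-bromo-2-hydroxy-6-methoxybenzaldehyde | COc1cc(Br)cc(O)c1C=O | starting material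
2 | 4-bromo-2-methoxy-6-(methoxymethoxy)benzaldehyde | COCOc1cc(Br)cc(OC)c1C=O | intermediate
3 | 4-methoxystyrene | C=Cc1ccc(OC)cc1 | starting material
4 | 2-methoxy-6-(methoxymethoxy)-4-[(E)-2-(4-methoxyphenyl)ethenyl]benzaldehyde | COCOc1cc(/C=C/c2ccc(OC)cc2)cc(OC)c1C=O | intermediate
5 | 2-ethynyl-1-methoxy-3-(methoxymethoxy)-5-[(E)-2-(4-methoxyphenyl)ethenyl]benzene | COCOc1cc(/C=C/c2ccc(OC)cc2)cc(OC)c1C#C | intermediate
6 | acenaphthoquinone | O=C1C(=O)c2cccc3cccc1c23 | starting material
7 | mac diol, cis-1,2-dimethyl-1,2-dihydroacenaphthylene-1,2-diol (meso) | C[C@]1(O)c2cccc3cccc(c23)[C@@]1(C)O | intermediate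
8 | ring-A (E)-alkenyl catecholboronate | COCOc1cc(/C=C/c2ccc(OC)cc2)cc(OC)c1/C=C/B1Oc2ccccc2O1 | intermediate (not isolated)
9 | ring-A (E)-alkenyl B(mac) ester | COCOc1cc(/C=C/c2ccc(OC)cc2)cc(OC)c1/C=C/B1O[C@@]2(C)c3cccc4cccc(c34)[C@@]2(C)O1 | intermediate
10 | 3,5-dimethoxyphenol | COc1cc(O)cc(OC)c1 | starting material
11 | 3,5-dimethoxyphenyl trifluoromethanesulfonate | COc1cc(OC)cc(OS(=O)(=O)C(F)(F)F)c1 | intermediate
12 | 2-bromo-5-methoxyphenol | COc1ccc(Br)c(O)c1 | starting material
13 | 3-bromo-2-hydroxy-6-methoxybenzaldehyde | COc1ccc(Br)c(O)c1C=O | intermediate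
14 | 2,4-dimethoxybenzyl alcohol | COc1ccc(CO)c(OC)c1 | starting material
15 | 3-bromo-2-[(2,4-dimethoxybenzyl)oxy]-6-methoxybenzaldehyde | COc1ccc(COc2c(Br)ccc(OC)c2C=O)c(OC)c1 | intermediate
16 | 3,5-dimethoxyphenylmagnesium bromide | COc1cc(OC)cc([Mg]Br)c1 | starting material
17 | {3-bromo-2-[(2,4-dimethoxybenzyl)oxy]-6-methoxyphenyl}(3,5-dimethoxyphenyl)methanol (racemic) | COc1ccc(COc2c(Br)ccc(OC)c2C(O)c2cc(OC)cc(OC)c2)c(OC)c1 | intermediate
18 | {3-bromo-2-[(2,4-dimethoxybenzyl)oxy]-6-methoxyphenyl}(3,5-dimethoxyphenyl)methanone | COc1ccc(COc2c(Br)ccc(OC)c2C(=O)c2cc(OC)cc(OC)c2)c(OC)c1 | intermediate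
19 | hydrazone of 18 | COc1ccc(COc2c(Br)ccc(OC)c2C(=NN)c2cc(OC)cc(OC)c2)c(OC)c1 | intermediate
20 | diaryldiazomethane from 19 | COc1ccc(COc2c(Br)ccc(OC)c2C(=[N+]=[N-])c2cc(OC)cc(OC)c2)c(OC)c1 | intermediate (not isolated)
21 | (2R,3S)-7-bromo-2-(2,4-dimethoxyphenyl)-3-(3,5-dimethoxyphenyl)-4-methoxy-2,3-dihydrobenzofuran (cis) | Brc1ccc(OC)c2c1O[C@@H](c1ccc(OC)cc1OC)[C@H]2c1cc(OC)cc(OC)c1 | intermediate
22 | (2S,3S)-7-bromo-2-(2,4-dimethoxyphenyl)-3-(3,5-dimethoxyphenyl)-4-methoxy-2,3-dihydrobenzofuran (trans, fragment 2) | Brc1ccc(OC)c2c1O[C@H](c1ccc(OC)cc1OC)[C@H]2c1cc(OC)cc(OC)c1 | intermediate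
23 | 7-lithio derivative of 22 | [Li]c1ccc(OC)c2c1O[C@H](c1ccc(OC)cc1OC)[C@H]2c1cc(OC)cc(OC)c1 | intermediate (not isolated)
24 | lithium aryl(alkenyl) B(mac) ate complex | [Li+].COCOc1cc(/C=C/c2ccc(OC)cc2)cc(OC)c1/C=C/[B-]1(c2ccc(OC)c3c2O[C@H](c2ccc(OC)cc2OC)[C@H]3c2cc(OC)cc(OC)c2)O[C@@]2(C)c3cccc4cccc(c34)[C@@]2(C)O1 | intermediate (not isolated)
25 | B(mac) ester of (1R,2S)-1-[fragment 2 aryl]-2-(3,5-dimethoxyphenyl)-2-{2-methoxy-6-(methoxymethoxy)-4-[(E)-2-(4-methoxyphenyl)ethenyl]phenyl}ethylboronic acid | B1(O[C@@]2(C)c3cccc4cccc(c34)[C@@]2(C)O1)[C@@H](c1ccc(OC)c2c1O[C@H](c1ccc(OC)cc1OC)[C@H]2c1cc(OC)cc(OC)c1)[C@@H](c1cc(OC)cc(OC)c1)c1c(OC)cc(/C=C/c2ccc(OC)cc2)cc1OCOC | intermediate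
26 | (1R,2S) alcohol from 25 | O[C@@H](c1ccc(OC)c2c1O[C@H](c1ccc(OC)cc1OC)[C@H]2c1cc(OC)cc(OC)c1)[C@@H](c1cc(OC)cc(OC)c1)c1c(OC)cc(/C=C/c2ccc(OC)cc2)cc1OCOC | intermediate
27 | (1R,2S) phenol alcohol (26 without MOM) | O[C@@H](c1ccc(OC)c2c1O[C@H](c1ccc(OC)cc1OC)[C@H]2c1cc(OC)cc(OC)c1)[C@@H](c1cc(OC)cc(OC)c1)c1c(OC)cc(/C=C/c2ccc(OC)cc2)cc1O | intermediate (not isolated)
28 | nona-O-methyl gnetumontanin B (2S,3S,2'S,3'S) | COc1ccc(/C=C/c2cc(OC)c3c(c2)O[C@H](c2ccc(OC)c4c2O[C@H](c2ccc(OC)cc2OC)[C@H]4c2cc(OC)cc(OC)c2)[C@H]3c2cc(OC)cc(OC)c2)cc1 | intermediate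
29 | gnetumontanin B | Oc1ccc(/C=C/c2cc(O)c3c(c2)O[C@H](c2ccc(O)c4c2O[C@H](c2ccc(O)cc2O)[C@H]4c2cc(O)cc(O)c2)[C@H]3c2cc(O)cc(O)c2)cc1 | target

**Totals**
Total step count: 17. Longest linear sequence: 11 steps (steps 7–17, from 2-bromo-5-methoxyphenol).

**Steps most likely to fail**

Step 14 (key step). The ate complex may hand its alkenyl or aryl group directly to palladium (Suzuki-type coupling), the benzylic palladium intermediate may lose the C2 hydrogen, reductive elimination next to the 2,6-dioxygenated ring may be slow, or facial selection may be poor. The fallback sets out from 4 and 22 and comes back at 28; it builds the same two bonds stepwise without control at C3 and relies on the fixed C2'/C3' centers to make the C3 epimers separable diastereomers. Grignard reagent 16 adds to aldehyde 4 to give the diaryl carbinol F1. Dess–Martin oxidation gives the diaryl ketone F2. Corey–Chaykovsky methylenation (trimethylsulfonium iodide, KOt-Bu, DMSO) gives the 2,2-diaryl epoxide F3. ZnI2-promoted Meinwald rearrangement (toluene, rt) gives the 2,2-diarylacetaldehyde F4. Aryllithium 23 (from 22, t-BuLi, THF, −78 °C) adds to give the triarylethanol mixture F5. Methanolic HCl as in step 16 closes the trans ring to give 28 together with its (2R,3R,2'S,3'S) diastereomer F6, and the two are separated by chromatography.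

Step 11. Condensation may stall, because the carbonyl is shielded on both faces by the 2,6-disubstituted ring. The fallback sets out from 15 and comes back at 19; it forms the C=N bond by addition to a nitrile instead of condensation at a ketone. Aldehyde 15 is converted into the benzonitrile F7 (I2, aqueous NH3, THF, rt). Grignard reagent 16 adds to the nitrile (THF, reflux; MeOH quench) to give the N–H ketimine F8. Exchange with hydrazine (N2H4·H2O, AcOH, EtOH, rt→50 °C) gives hydrazone 19.

Step 16. The C2 cation may lose the C3 hydrogen to a triarylethylene, which would erase C3, or the cleaved MOM fragment may alkylate the resorcinol rings. The fallback sets out from 25 and comes back at 28; it closes the ring by stereospecific displacement instead of ionization. The MOM group is removed at the boronate stage, where C2 cannot ionize (HCl in MeOH/THF, 0→40 °C), to give the phenol boronate F9. Oxidation with NaOH/H2O2 gives phenol alcohol 27, now isolated. Mitsunobu cyclodehydration (PPh3, DIAD, THF, 0 °C) closes O1–C2 with inversion at the (1R) carbinol, which gives the trans ring of 28 directly.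

**Further compounds**
F1 | step 14 | {2-methoxy-6-(methoxymethoxy)-4-[(E)-2-(4-methoxyphenyl)ethenyl]phenyl}(3,5-dimethoxyphenyl)methanol (racemic) | COCOc1cc(/C=C/c2ccc(OC)cc2)cc(OC)c1C(O)c1cc(OC)cc(OC)c1
F2 | step 14 | {2-methoxy-6-(methoxymethoxy)-4-[(E)-2-(4-methoxyphenyl)ethenyl]phenyl}(3,5-dimethoxyphenyl)methanone | COCOc1cc(/C=C/c2ccc(OC)cc2)cc(OC)c1C(=O)c1cc(OC)cc(OC)c1
F3 | step 14 | 2-(3,5-dimethoxyphenyl)-2-{2-methoxy-6-(methoxymethoxy)-4-[(E)-2-(4-methoxyphenyl)ethenyl]phenyl}oxirane (racemic) | COCOc1cc(/C=C/c2ccc(OC)cc2)cc(OC)c1C3(CO3)c1cc(OC)cc(OC)c1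
F4 | step 14 | 2-(3,5-dimethoxyphenyl)-2-{2-methoxy-6-(methoxymethoxy)-4-[(E)-2-(4-methoxyphenyl)ethenyl]phenyl}acetaldehyde (racemic) | COCOc1cc(/C=C/c2ccc(OC)cc2)cc(OC)c1C(C=O)c1cc(OC)cc(OC)c1
F5 | step 14 | triarylethanol 26 as a mixture of isomers at the carbinol and diarylmethine carbons | OC(c1ccc(OC)c2c1O[C@H](c1ccc(OC)cc1OC)[C@H]2c1cc(OC)cc(OC)c1)C(c1cc(OC)cc(OC)c1)c1c(OC)cc(/C=C/c2ccc(OC)cc2)cc1OCOC
F6 | step 14 | (2R,3R,2'S,3'S) diastereomer of 28 | COc1ccc(/C=C/c2cc(OC)c3c(c2)O[C@@H](c2ccc(OC)c4c2O[C@H](c2ccc(OC)cc2OC)[C@H]4c2cc(OC)cc(OC)c2)[C@@H]3c2cc(OC)cc(OC)c2)cc1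
F7 | step 11 | 3-bromo-2-[(2,4-dimethoxybenzyl)oxy]-6-methoxybenzonitrile | COc1ccc(COc2c(Br)ccc(OC)c2C#N)c(OC)c1
F8 | step 11 | N–H ketimine of 18 | COc1ccc(COc2c(Br)ccc(OC)c2C(=N)c2cc(OC)cc(OC)c2)c(OC)c1
F9 | step 16 | phenol B(mac) ester (25 without MOM) | B1(O[C@@]2(C)c3cccc4cccc(c34)[C@@]2(C)O1)[C@@H](c1ccc(OC)c2c1O[C@H](c1ccc(OC)cc1OC)[C@H]2c1cc(OC)cc(OC)c1)[C@@H](c1cc(OC)cc(OC)c1)c1c(OC)cc(/C=C/c2ccc(OC)cc2)cc1O
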